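The numbers in the tables stem from a simulated flask for an exercise; noise was put on by code.

In a one-step world your ledger for Q, the limiting reagent against 1.50 equiv of G, has a single entry: each Q lost is a D gained. The spring run shows that these books need more lines.

- spring: Q 0.10 M; G 1.5 equiv; run made earlier
- flask: Q 0.050 M; G 1.50 equiv; time 80 min; volume of the second phase over the first 1.0

spring run (percent of the Q charged)

| time / min | D / % | Q / % |
|---|---|---|
| 1.33 | 7.2 | 93.0 |
| 2.00 | 12.1 | 86.8 |
| 4.00 | 23.9 | 73.1 |
| 6.00 | 30.0 | 57.8 |
| 10.0 | 38.1 | 36.8 |
| 15.0 | 43.5 | 19.6 |

(each reading ± 1 percentage point)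

- D is meant together with its L
- in the second phase: G, L; everything else is in the first
- charges count per volume of the first phase; a concentration in a rate is the amount of a species over the volume of its own phase; every rate counts per litre of the first phase
- candidate steps: E <-> G; Q + E -> D; D <-> L; D -> J; D <-> X
- the earlier runs hold the two phases in the same ratio of volumes as the flask asked about

- how much D and L together there is at 80 min, in percent of the Q charged
- part of the Q charged that has reacted at 80 min

At 15.0 min the spring run holds 19.6 % of Q and 43.5 % of D with its L, so 36.9 % stands on a third line, as neither. To follow that line, take the marginal share, a differential yield: D gained per Q lost over a stretch of readings. In the spring run, from 6.00 min to 10.0 min it reads 0.386, and from there to 15.0 min it reads 0.314. Booking the remaining Q at this second share gives 49.7 % of D.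

But the second share reads lower than the first, so go round once more: shrunk by the same factor, the next marginal share is 0.256, and this is the share to carry. It closes the books at 48.5 %, taking the spring percentages for the flask.

Does Q finish? Its pseudo-first-order decay constant reads 0.120 min⁻¹ in the spring run. Even halved, for the halved c_Q, my estimate leaves 0.834 % of Q in the flask at 80 min. The readings do not split the third line, so any later loss from D stays unbooked in my figure.

The forecast gave 38 % and 98 %, lower on D than my ledger, holding that “Any slow leak to J would lower that”. The flask gives 43.5 % and 100 %.

    E ⇌ G, rate k1*([E] - [G]/K1) per volume of the first phase (partition coefficient = 0.430, kL = 0.0260 min⁻¹)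
    Q + E → D (k = 23.0 L mol⁻¹ min⁻¹)
    D ⇌ L, rate k3*([D] - [L]/K3) per volume of the first phase (partition coefficient = 7.70, kL = 0.0350 min⁻¹)
    D → J (k = 0.0200 min⁻¹)
    D ⇌ X (K = 2.90, k = 0.0940 min⁻¹)

Restart the ledger from this flask at 8.00 min, with Q at 52.3 % and D with L at 33.4 %: the share books 46.8 % at the end, against 43.5 %. For the neighbour flask read at 20 min, with Q at 11.7 %, it books 43.8 %, and that flask holds 43.0 %. The asked flask is not at rest at 80 min, although Q stands at 0 %: left until 800 min, its D with L falls from 43.5 % to 21.1 % and its X from 31.5 % to 5.36 %, while its J rises from 25.0 % to 73.6 %.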